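Start from the balance: in the north run, free monomer plus monomer in chains stands at 99.0% of the charge at 8.00 min. So read either one.

common to all: free monomer 0.12 M; pre-initiator 0.70 mM
- north: transfer agent 3.6 mM; the very flask that is asked about, followed so far
- flask: transfer agent 3.60 mM; time 80 min

north run (percent of the free monomer charged)

| time / min | monomer in chains / % | free monomer / % |
|---|---|---|
| 1.50 | 0 | 101 |
| 3.00 | 6 | 95 |
| 5.00 | 18 | 87 |
| 6.00 | 24 | 76 |
| 8.00 | 38 | 61 |
| 10.0 | 51 | 52 |

(readings scatter by 2 percentage points)

- the average divides the monomer in chains by the number of chains begun, living and dead together
- the earlier runs do not show the number of chains; that part of a forecast is a guess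

- average number of monomer units in a chain (chains begun, living or dead) at 80 min
- part of the free monomer that has reacted at 80 min

Climb the ladder of times for this flask, which has the north recipe. First rung: the wait. The north run shows 0% monomer in chains at 1.50 min, and 6% at 3.00 min.

Second rung: treat free monomer as pseudo-first-order. Between 5.00 min and 10.0 min the north readings give a half-life of 6.73 min, longer than the 1.50 min of the first reading.

Third rung: the asked time, far longer than that half-life. Divide it by the half-life to get the half-life count, 11.9. If the half-life holds, my count leaves 0.0265% of the free monomer. The count says nothing about chains.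

The forecast gives dp 28 (22 to 42) and c 96% (82% to 100%), lower on c than my count. On chains it says: “The chain count is a guess.”

The flask gives dp 342 and c 99.9%.

    free monomer + initiator → living end + monomer in chains (k = 0.430 M⁻¹ s⁻¹)
    free monomer + living end → monomer in chains + living end, rate k2*[living end]*[free monomer] (k = 26.0 M⁻¹ s⁻¹)
    living end + transfer agent → dead chain (kL = 0.390 M⁻¹ s⁻¹)
    pre-initiator → initiator (k = 3.20 × 10⁻⁴ s⁻¹)
    free monomer → decomposition product (k = 3.40 × 10⁻⁶ s⁻¹)

At 80.0 min this flask holds 0.349 mM of chains begun, living ends plus dead chains, with 91% of the transfer agent still there. Use the half-life again on this flask: 40.0 min is 5.94 half-lives, which leaves 1.62% of the free monomer. The flask holds 1.04% free monomer then.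

Now take the neighbour flask, with 0.014 M of transfer agent. Assume the half-life grows in step with that charge. The neighbour's count falls to 3.05, which leaves 12.1% of its free monomer. The neighbour computes to 7.47% free monomer left, c 92.5%, dp 206.

The data are simulated for an exercise.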